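**Retrosynthetic overview**
1. Target 28 is a meso tetrahydrofuran (O1, C2–C5) with aryl groups on C2 and C5 and CH2OAc arms on C3 and C4. The arms are cis to each other and each aryl is trans to its neighbouring arm. It goes back, by desilylation, acid equilibration of the benzylic centres, acetylation and lactone reduction, to the cis-fused furo[3,4-c]furan-1-one 24.
2. Structural feature used: C2 is bonded to O1 and to an electron-rich aryl ring. In the ring-opened ether C5–O1–C2H2–Ar its C–H bonds are therefore the most hydridic in the molecule, and they lie 1,5 to C3. The cis C3/C4 arms can be tied into a gamma-butyrolactone in which C3 is the alpha-carbon.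
3. Key disconnection C2–C3: a dirhodium carbene at C3 of diazo lactone 23 inserts into a C–H bond of O1–C2H2Ar.
4. Compound 23 comes from an anti allylboration (C4–C5 bond, both centres set), imidate O-alkylation, hydroboration, oxidation to the acid, lactonisation and deacylative diazo transfer.
5. Ring order: lactone first (step 11), tetrahydrofuran second (step 13). The lactone is opened again in step 14.

Key step: step 13

Remark on the chemistry: 28 has a mirror plane through O1 and the midpoint of C3–C4 (2R,3S,4R,5S, meso), so all chiral intermediates are used as racemates and their SMILES show one enantiomer.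
Abbreviations: TBS = tert-butyldimethylsilyl; Ar = 3,4-bis(tert-butyldimethylsilyloxy)phenyl. The numbering O1, C2–C5 of 28 is used for all intermediates.

**Step 1**
Reactants: 1 3,4-dihydroxybenzaldehyde; 2 tert-butyldimethylsilyl chloride
Product: 3 3,4-bis(tert-butyldimethylsilyloxy)benzaldehyde
Conditions: TBSCl (2.4 equiv), imidazole (5 equiv), DMF, 0 °C to rt
Reagents that add atoms: tert-butyldimethylsilyl chloride CC(C)(C)[Si](C)(C)Cl
Why: Imidazole-promoted silyl ether formation caps both phenols, leaves the aldehyde alone, and avoids benzyl groups whose C–H bonds would compete in step 13.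

**Step 2**
Reactants: 3 3,4-bis(tert-butyldimethylsilyloxy)benzaldehyde
Product: 4 [3,4-bis(tert-butyldimethylsilyloxy)phenyl]methanol
Conditions: NaBH4, MeOH–THF, 0 °C
Reagents that add atoms: none
Why: Borohydride reduction of an aromatic aldehyde is fast at 0 °C, where aryl silyl ethers are not yet attacked by methanol.

**Step 3**
Reactants: 4 [3,4-bis(tert-butyldimethylsilyloxy)phenyl]methanol; 5 trichloroacetonitrile
Product: 6 3,4-bis(tert-butyldimethylsilyloxy)benzyl 2,2,2-trichloroacetimidate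
Conditions: Cl3CCN (3 equiv), DBU (0.1 equiv), CH2Cl2, 0 °C
Reagents that add atoms: trichloroacetonitrile N#CC(Cl)(Cl)Cl
Why: Base-catalysed addition of the alcohol to the nitrile (trichloroacetimidate formation) needs only a catalytic amount of DBU in dry solvent, too little to desilylate the phenols.

**Step 4**
Reactants: 7 (Z)-but-2-ene-1,4-diol; 2 tert-butyldimethylsilyl chloride
Product: 8 (Z)-4-(tert-butyldimethylsilyloxy)but-2-en-1-ol
Conditions: NaH (1.0 equiv), THF, 0 °C to rt; then TBSCl (1.0 equiv)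
Reagents that add atoms: tert-butyldimethylsilyl chloride CC(C)(C)[Si](C)(C)Cl
Why: Monosilylation of a symmetrical diol through its sparingly soluble monosodium alkoxide favours the monoether over the bis-ether.

**Step 5**
Reactants: 8 (Z)-4-(tert-butyldimethylsilyloxy)but-2-en-1-ol; 9 acetic anhydride
Product: 10 (Z)-4-(tert-butyldimethylsilyloxy)but-2-enyl acetate
Conditions: Ac2O, Et3N, DMAP (cat.), CH2Cl2, 0 °C to rt
Reagents that add atoms: acetic anhydride CC(=O)OC(C)=O
Why: DMAP-catalysed acetylation turns the allylic alcohol into a leaving group that zerovalent palladium can ionise.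

**Step 6**
Reactants: 10 (Z)-4-(tert-butyldimethylsilyloxy)but-2-enyl acetate; 11 bis(pinacolato)diboron
Product: 12 (E)-4-(tert-butyldimethylsilyloxy)but-2-enylboronic acid pinacol ester
Conditions: B2pin2 (1.1 equiv), Pd2(dba)3 (2.5 mol%), DMSO, 50 °C
Reagents that add atoms: bis(pinacolato)diboron CC1(C)OB(OC1(C)C)B1OC(C)(C)C(C)(C)O1
Why: In this palladium-catalysed allylic borylation the acetate ionises to a pi-allyl complex of divalent palladium, which relaxes to its syn form before boryl transfer to the unsubstituted terminus, so the Z acetate should give the linear E boronate.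

**Step 7**
Reactants: 12 (E)-4-(tert-butyldimethylsilyloxy)but-2-enylboronic acid pinacol ester; 3 3,4-bis(tert-butyldimethylsilyloxy)benzaldehyde
Product: 14 rac-(1S*,2R*)-1-Ar-2-(TBSOCH2)but-3-en-1-ol (anti), via pinacol borate ester 13 (not isolated)
Conditions: toluene, 4 Å MS, rt to 50 °C; aqueous NaHCO3 work-up
Reagents that add atoms: none
Why: Allylboration through a closed chair Zimmerman–Traxler transition state, in which the E double bond places CH2OTBS and the aldehyde aryl group both equatorial, forms C4–C5 and sets the two centres anti, so the C5 aryl is later trans to the C4 arm.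

**Step 8**
Reactants: 14 rac-(1S*,2R*)-1-Ar-2-(TBSOCH2)but-3-en-1-ol; 6 3,4-bis(tert-butyldimethylsilyloxy)benzyl 2,2,2-trichloroacetimidate
Product: 15 rac-(1S*,2R*)-1-Ar-1-(ArCH2O)-2-(TBSOCH2)but-3-ene (anti arylmethyl ether)
Conditions: 6 (1.5 equiv), La(OTf)3 (5 mol%), toluene, 0 °C to rt
Reagents that add atoms: none
Why: Acid-catalysed trichloroacetimidate O-alkylation, as practised for p-methoxybenzyl ethers, should work because the electron-rich imidate ionises under a lanthanide triflate too mild to ionise the C5 alcohol, and because no free alkoxide is present to pull silyl groups off the phenols, so C5 keeps its configuration.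

**Step 9**
Reactants: 15 rac-(1S*,2R*)-1-Ar-1-(ArCH2O)-2-(TBSOCH2)but-3-ene
Product: 17 rac-(3R*,4S*)-4-Ar-4-(ArCH2O)-3-(TBSOCH2)butan-1-ol, via B-alkyl-9-BBN adduct 16 (not isolated)
Conditions: 9-BBN (1.5 equiv), THF, 0 °C to rt; then 30% H2O2, pH 7 phosphate buffer, 0 °C to rt
Reagents that add atoms: hydrogen peroxide OO; 9-borabicyclo[3.3.1]nonane B1C2CCCC1CCC2 (its atoms stay only in 16)
Why: Hydroboration with 9-BBN puts boron on the terminal carbon of the monosubstituted alkene for steric reasons, and oxidation at pH 7 spares the base-labile aryl silyl ethers.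

**Step 10**
Reactants: 17 rac-(3R*,4S*)-4-Ar-4-(ArCH2O)-3-(TBSOCH2)butan-1-ol
Product: 19 rac-(3R*,4S*)-4-Ar-4-(ArCH2O)-3-(TBSOCH2)butanoic acid, via aldehyde 18 (not isolated)
Conditions: TEMPO (0.2 equiv), PhI(OAc)2 (2.5 equiv), CH2Cl2–H2O 2:1, rt
Reagents that add atoms: water O
Why: Oxoammonium oxidation (TEMPO with PhI(OAc)2 and water) takes the primary alcohol through the aldehyde hydrate to the acid and is known to tolerate silyl ethers and electron-rich benzyl ethers.

**Step 11**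
Reactants: 19 rac-(3R*,4S*)-4-Ar-4-(ArCH2O)-3-(TBSOCH2)butanoic acid
Product: 21 rac-(4R*)-4-[(S*)-Ar(ArCH2O)methyl]dihydrofuran-2(3H)-one, via hydroxy acid 20 (not isolated)
Conditions: camphorsulfonic acid (0.2 equiv), MeOH–CH2Cl2 1:1, 0 °C to rt
Reagents that add atoms: none
Why: Acid methanolysis removes a primary alkyl silyl ether much faster than aryl silyl ethers, and the freed gamma-hydroxy acid lactonises at once (5-exo-trig), with only one lactone possible because only the carbon attached to C3 is at the acid level.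

**Step 12**
Reactants: 21 rac-(4R*)-4-[(S*)-Ar(ArCH2O)methyl]dihydrofuran-2(3H)-one
Product: 23 rac-(4R*)-3-diazo-4-[(S*)-Ar(ArCH2O)methyl]dihydrofuran-2(3H)-one, via trifluoroacetyl lactone 22 (not isolated)
Conditions: LiHMDS (1.1 equiv), THF, −78 °C, then CF3CO2CH2CF3 (1.2 equiv); dilute HCl wash; crude 22, 4-acetamidobenzenesulfonyl azide (1.5 equiv), Et3N (1.5 equiv), H2O (1 equiv), MeCN, rt
Reagents that add atoms: 4-acetamidobenzenesulfonyl azide CC(=O)Nc1ccc(cc1)S(=O)(=O)N=[N+]=[N-]; 2,2,2-trifluoroethyl trifluoroacetate O=C(OCC(F)(F)F)C(F)(F)F (its acyl group stays only in 22)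
Why: In this deacylative form of the Regitz diazo transfer, Claisen trifluoroacetylation of the lithium enolate activates C3 and the azide then delivers N2 with loss of the trifluoroacetyl group, a sequence established for butyrolactones that leaves C4 and C5 untouched.

**Step 13**
Reactants: 23 rac-(4R*)-3-diazo-4-[(S*)-Ar(ArCH2O)methyl]dihydrofuran-2(3H)-one
Product: 24 rac-(3aR*,4S*,6S*,6aR*)-4,6-di-Ar-tetrahydro-1H,3H-furo[3,4-c]furan-1-one (cis-fused; 4-aryl convex; 6-aryl concave)
Conditions: Rh2(OAc)4 (2 mol%), CH2Cl2, 4 Å MS, reflux, slow addition of 23 (high dilution)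
Reagents that add atoms: none
Why: Rh2(OAc)4 expels N2 from 23 to give an electrophilic carbene at the lactone alpha-carbon C3, whose empty p orbital takes up one C–H bond of the O1–C2H2Ar group in a concerted but asynchronous, hydride-transfer-like three-centre event that forms C2–C3 and C3–H and frees the catalyst. The closest known reaction type is the dirhodium-catalysed 1,5 C–H insertion of 3-diazo-4-(arylmethoxymethyl)butyrolactones, and of alpha-diazo esters next to ether oxygen, to give tetrahydrofurans. One ring closes, the tetrahydrofuran (C3, C4, C5, O1, C2), by 1,5 insertion through a five-membered array annulated to the existing lactone. C3 (C6a of 24) is set by C4, because the ether can reach the carbene only from the lactone face that carries the C4 side chain and a trans-fused 3,7-dioxabicyclo[3.3.0]octane is too strained, so the fusion is cis. C2 (C6 of 24) is set by the catalyst: the dirhodium core and its acetates depart from the convex side of the closing ring, so the C2 aryl turns away from them and should end cis to the carbonyl on the concave face, as benzylic ethers generally do in such insertions, which is why this centre is not relied on here but equilibrated in step 16, and any convex epimer needs no separation. The selectivity the step does need is chemoselectivity over 1,2-hydride shift from C4–H, attack on the C5 arene and carbene dimerisation, and it rests on the double activation of C2–H by O1 and a p-silyloxyaryl group, on the ring-held C4–H lying off the axis of the carbene p orbital, on silyl rather than benzyl phenol protection (no rival benzylic C–H, shielded arenes), on acetate rather than perfluorocarboxylate ligands, and on slow addition.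

**Step 14**
Reactants: 24 rac-(3aR*,4S*,6S*,6aR*)-4,6-di-Ar-tetrahydro-1H,3H-furo[3,4-c]furan-1-one
Product: 25 rac-[(2S*,3S*,4R*,5S*)-2,5-di-Ar-tetrahydrofuran-3,4-diyl]dimethanol
Conditions: LiAlH4, THF, 0 °C; Rochelle salt work-up
Reagents that add atoms: none
Why: Hydride reduction of a lactone to the 1,4-diol is standard, is kept brief at 0 °C so that the aryl silyl ethers persist, and touches no stereocentre.

**Step 15**
Reactants: 25 rac-[(2S*,3S*,4R*,5S*)-2,5-di-Ar-tetrahydrofuran-3,4-diyl]dimethanol; 9 acetic anhydride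
Product: 26 rac-[(2S*,3S*,4R*,5S*)-2,5-di-Ar-tetrahydrofuran-3,4-diyl]bis(methylene) diacetate (2,3-cis; 3,4-cis; 4,5-trans)
Conditions: Ac2O, pyridine, DMAP (cat.), CH2Cl2, 0 °C to rt
Reagents that add atoms: acetic anhydride CC(=O)OC(C)=O
Why: DMAP-catalysed acetylation of the two primary alcohols runs under basic conditions, which keeps the acid-sensitive diol from rearranging to a furofuran.

**Step 16**
Reactants: 26 rac-[(2S*,3S*,4R*,5S*)-2,5-di-Ar-tetrahydrofuran-3,4-diyl]bis(methylene) diacetate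
Product: 27 [(2R,3S,4R,5S)-2,5-di-Ar-tetrahydrofuran-3,4-diyl]bis(methylene) diacetate (meso; 2,3-trans; 3,4-cis; 4,5-trans)
Conditions: BF3·OEt2 (20 mol%), CH2Cl2, −20 to 0 °C, until the composition no longer changes; Et3N quench
Reagents that add atoms: none
Why: In this acid-promoted benzylic epimerisation, known for 2,5-diaryltetrahydrofuran and furofuran lignans, reversible heterolysis of O1–C2 (or O1–C5) gives a p-silyloxybenzyl cation that recloses, and among the three isomers that share the cis C3/C4 arms the one with both aryls trans to their neighbouring CH2OAc is the least strained, so thermodynamic control sets C2 and confirms C5.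

**Step 17**
Reactants: 27 [(2R,3S,4R,5S)-2,5-di-Ar-tetrahydrofuran-3,4-diyl]bis(methylene) diacetate
Product: 28 [(2R,3S,4R,5S)-2,5-bis(3,4-dihydroxyphenyl)tetrahydrofuran-3,4-diyl]bis(methylene) diacetate (CNP0416169.1)
Conditions: Bu4NF (4.4 equiv), AcOH (6 equiv), THF, 0 °C, argon
Reagents that add atoms: none
Why: Fluoride cleaves aryl silyl ethers within minutes, and the acetic acid buffer protonates each phenoxide as it forms, so the acetates are not transesterified and the catechols are neither oxidised nor epimerised.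

**Compound list**
1 | 3,4-dihydroxybenzaldehyde | O=Cc1ccc(O)c(O)c1 | starting material
2 | tert-butyldimethylsilyl chloride | CC(C)(C)[Si](C)(C)Cl | starting material
3 | 3,4-bis(tert-butyldimethylsilyloxy)benzaldehyde | O=Cc1ccc(O[Si](C)(C)C(C)(C)C)c(O[Si](C)(C)C(C)(C)C)c1 | intermediate
4 | [3,4-bis(tert-butyldimethylsilyloxy)phenyl]methanol | OCc1ccc(O[Si](C)(C)C(C)(C)C)c(O[Si](C)(C)C(C)(C)C)c1 | intermediate
5 | trichloroacetonitrile | N#CC(Cl)(Cl)Cl | starting material
6 | 3,4-bis(tert-butyldimethylsilyloxy)benzyl 2,2,2-trichloroacetimidate | N=C(OCc1ccc(O[Si](C)(C)C(C)(C)C)c(O[Si](C)(C)C(C)(C)C)c1)C(Cl)(Cl)Cl | intermediate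
7 | (Z)-but-2-ene-1,4-diol | OC/C=C\CO | starting material
8 | (Z)-4-(tert-butyldimethylsilyloxy)but-2-en-1-ol | OC/C=C\CO[Si](C)(C)C(C)(C)C | intermediate
9 | acetic anhydride | CC(=O)OC(C)=O | starting material
10 | (Z)-4-(tert-butyldimethylsilyloxy)but-2-enyl acetate | CC(=O)OC/C=C\CO[Si](C)(C)C(C)(C)C | intermediate
11 | bis(pinacolato)diboron | CC1(C)OB(OC1(C)C)B1OC(C)(C)C(C)(C)O1 | starting material
12 | (E)-4-(tert-butyldimethylsilyloxy)but-2-enylboronic acid pinacol ester | CC(C)(C)[Si](C)(C)OC/C=C/CB1OC(C)(C)C(C)(C)O1 | intermediate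
13 | pinacol borate ester of 14 (racemic, anti) | C=C[C@H](CO[Si](C)(C)C(C)(C)C)[C@@H](c1ccc(O[Si](C)(C)C(C)(C)C)c(O[Si](C)(C)C(C)(C)C)c1)OB1OC(C)(C)C(C)(C)O1 | intermediate
14 | rac-(1S*,2R*)-1-Ar-2-(TBSOCH2)but-3-en-1-ol (anti) | C=C[C@H](CO[Si](C)(C)C(C)(C)C)[C@@H](c1ccc(O[Si](C)(C)C(C)(C)C)c(O[Si](C)(C)C(C)(C)C)c1)O | intermediate
15 | rac-(1S*,2R*)-1-Ar-1-(ArCH2O)-2-(TBSOCH2)but-3-ene | C=C[C@H](CO[Si](C)(C)C(C)(C)C)[C@@H](c1ccc(O[Si](C)(C)C(C)(C)C)c(O[Si](C)(C)C(C)(C)C)c1)OCc1ccc(O[Si](C)(C)C(C)(C)C)c(O[Si](C)(C)C(C)(C)C)c1 | intermediate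
16 | B-alkyl-9-BBN adduct of 15 (boron on the terminal carbon) | C(CB1C2CCCC1CCC2)[C@H](CO[Si](C)(C)C(C)(C)C)[C@@H](c1ccc(O[Si](C)(C)C(C)(C)C)c(O[Si](C)(C)C(C)(C)C)c1)OCc1ccc(O[Si](C)(C)C(C)(C)C)c(O[Si](C)(C)C(C)(C)C)c1 | intermediate
17 | rac-(3R*,4S*)-4-Ar-4-(ArCH2O)-3-(TBSOCH2)butan-1-ol | OCC[C@H](CO[Si](C)(C)C(C)(C)C)[C@@H](c1ccc(O[Si](C)(C)C(C)(C)C)c(O[Si](C)(C)C(C)(C)C)c1)OCc1ccc(O[Si](C)(C)C(C)(C)C)c(O[Si](C)(C)C(C)(C)C)c1 | intermediate
18 | rac-(3R*,4S*)-4-Ar-4-(ArCH2O)-3-(TBSOCH2)butanal | O=CC[C@H](CO[Si](C)(C)C(C)(C)C)[C@@H](c1ccc(O[Si](C)(C)C(C)(C)C)c(O[Si](C)(C)C(C)(C)C)c1)OCc1ccc(O[Si](C)(C)C(C)(C)C)c(O[Si](C)(C)C(C)(C)C)c1 | intermediate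
19 | rac-(3R*,4S*)-4-Ar-4-(ArCH2O)-3-(TBSOCH2)butanoic acid | OC(=O)C[C@H](CO[Si](C)(C)C(C)(C)C)[C@@H](c1ccc(O[Si](C)(C)C(C)(C)C)c(O[Si](C)(C)C(C)(C)C)c1)OCc1ccc(O[Si](C)(C)C(C)(C)C)c(O[Si](C)(C)C(C)(C)C)c1 | intermediate
20 | rac-(3R*,4S*)-4-Ar-4-(ArCH2O)-3-(hydroxymethyl)butanoic acid | OC(=O)C[C@H](CO)[C@@H](c1ccc(O[Si](C)(C)C(C)(C)C)c(O[Si](C)(C)C(C)(C)C)c1)OCc1ccc(O[Si](C)(C)C(C)(C)C)c(O[Si](C)(C)C(C)(C)C)c1 | intermediate
21 | rac-(4R*)-4-[(S*)-Ar(ArCH2O)methyl]dihydrofuran-2(3H)-one | O=C1C[C@H](CO1)[C@@H](c1ccc(O[Si](C)(C)C(C)(C)C)c(O[Si](C)(C)C(C)(C)C)c1)OCc1ccc(O[Si](C)(C)C(C)(C)C)c(O[Si](C)(C)C(C)(C)C)c1 | intermediate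
22 | 3-trifluoroacetyl derivative of 21 (C3 undefined, largely enolised) | O=C1C(C(=O)C(F)(F)F)[C@H](CO1)[C@@H](c1ccc(O[Si](C)(C)C(C)(C)C)c(O[Si](C)(C)C(C)(C)C)c1)OCc1ccc(O[Si](C)(C)C(C)(C)C)c(O[Si](C)(C)C(C)(C)C)c1 | intermediate
23 | rac-(4R*)-3-diazo-4-[(S*)-Ar(ArCH2O)methyl]dihydrofuran-2(3H)-one | O=C1C(=[N+]=[N-])[C@H](CO1)[C@@H](c1ccc(O[Si](C)(C)C(C)(C)C)c(O[Si](C)(C)C(C)(C)C)c1)OCc1ccc(O[Si](C)(C)C(C)(C)C)c(O[Si](C)(C)C(C)(C)C)c1 | intermediate
24 | rac-(3aR*,4S*,6S*,6aR*)-4,6-di-Ar-tetrahydro-1H,3H-furo[3,4-c]furan-1-one (cis-fused, 4-aryl convex, 6-aryl concave) | O=C2[C@@H]1[C@H](CO2)[C@@H](c3ccc(O[Si](C)(C)C(C)(C)C)c(O[Si](C)(C)C(C)(C)C)c3)O[C@@H]1c1ccc(O[Si](C)(C)C(C)(C)C)c(O[Si](C)(C)C(C)(C)C)c1 | intermediate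
25 | rac-[(2S*,3S*,4R*,5S*)-2,5-di-Ar-tetrahydrofuran-3,4-diyl]dimethanol | OC[C@@H]1[C@H](CO)[C@@H](c2ccc(O[Si](C)(C)C(C)(C)C)c(O[Si](C)(C)C(C)(C)C)c2)O[C@@H]1c1ccc(O[Si](C)(C)C(C)(C)C)c(O[Si](C)(C)C(C)(C)C)c1 | intermediate
26 | rac-[(2S*,3S*,4R*,5S*)-2,5-di-Ar-tetrahydrofuran-3,4-diyl]bis(methylene) diacetate | CC(=O)OC[C@@H]1[C@H](COC(C)=O)[C@@H](c2ccc(O[Si](C)(C)C(C)(C)C)c(O[Si](C)(C)C(C)(C)C)c2)O[C@@H]1c1ccc(O[Si](C)(C)C(C)(C)C)c(O[Si](C)(C)C(C)(C)C)c1 | intermediate
27 | [(2R,3S,4R,5S)-2,5-di-Ar-tetrahydrofuran-3,4-diyl]bis(methylene) diacetate (meso) | CC(=O)OC[C@@H]1[C@H](COC(C)=O)[C@@H](c2ccc(O[Si](C)(C)C(C)(C)C)c(O[Si](C)(C)C(C)(C)C)c2)O[C@H]1c1ccc(O[Si](C)(C)C(C)(C)C)c(O[Si](C)(C)C(C)(C)C)c1 | intermediate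
28 | [(2R,3S,4R,5S)-2,5-bis(3,4-dihydroxyphenyl)tetrahydrofuran-3,4-diyl]bis(methylene) diacetate (meso) | CC(=O)OC[C@@H]1[C@H](COC(C)=O)[C@@H](c2ccc(O)c(O)c2)O[C@H]1c1ccc(O)c(O)c1 | target

**Total step count:** 17
**Longest linear sequence:** 14 steps (steps 4 to 17, from 7)

**Steps most likely to fail**

1. **Step 13.**
   - Risk: the carbene may be consumed by 1,2-hydride migration from C4 or by attack on the electron-rich C5 arene before it reaches the C2–H bond.
   - Fallback: it sets out from 3 and 14, returns at 24, and makes C2–C3 by enolate acylation instead of a carbene. Pinnick oxidation of 3 (NaClO2, NaH2PO4, 2-methylbut-2-ene, t-BuOH–H2O) gives 3,4-bis(tert-butyldimethylsilyloxy)benzoic acid F1. Steglich esterification with 14 (DCC, DMAP, CH2Cl2) gives the anti homoallylic aroate F2. The conditions of steps 9, 10 and 11 then lead through the primary alcohol F3 and the carboxylic acid F4 to the lactone aroate F5. LiHMDS (2.2 equiv, THF, −78 to 0 °C) should trigger an intramolecular Claisen-type transfer of the aroyl group from O1 to C3 through a five-membered tetrahedral intermediate. The resulting hydroxy beta-keto lactone should rest as the cis-fused cyclic hemiketal F6. Ionic reduction (Et3SiH, BF3·OEt2, CH2Cl2, −78 °C) of the aryl-stabilised oxocarbenium ion takes hydride on the convex face and gives 24.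

2. **Step 16.**
   - Risk: the equilibration may stop short of a one-sided composition. It may also be overtaken by capture of the C2 cation by the neighbouring acetate with acyl migration, by irreversible Friedel–Crafts closure onto the other arene, or by proton loss from C3.
   - Fallback: it sets out from 24, returns at 27, and moves the equilibration to the bicyclic lactone, where the only internal nucleophile that can recapture the cation is the C5 oxygen. Treating 24 with CF3CO2H in CH2Cl2 at 0 °C should give the all-convex lactone F7. This equilibrium may be less one-sided, so F7 is separated and recovered 24 is resubmitted. LiAlH4 (THF, 0 °C) gives the meso diol F8, and Ac2O with pyridine and DMAP gives 27.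

3. **Step 8.**
   - Risk: the acid catalyst may ionise the C5 benzylic alcohol, with loss of the anti relationship or self-etherification, or the imidate may rearrange before it alkylates the hindered alcohol.
   - Fallback: it sets out from 4 and 14, returns at 15, and forms the ether under neutral conditions. Appel bromination of 4 (CBr4, PPh3, CH2Cl2, 0 °C) gives 3,4-bis(tert-butyldimethylsilyloxy)benzyl bromide F9. Silver-promoted Williamson-type alkylation of 14 (Ag2O, 4 Å MS, toluene, dark, rt) gives 15 without acid and without a free alkoxide.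

**Further compounds**
F1 | step 13 | 3,4-bis(tert-butyldimethylsilyloxy)benzoic acid | OC(=O)c1ccc(O[Si](C)(C)C(C)(C)C)c(O[Si](C)(C)C(C)(C)C)c1
F2 | step 13 | rac-(1S*,2R*)-1-Ar-2-(TBSOCH2)but-3-enyl 3,4-bis(tert-butyldimethylsilyloxy)benzoate | C=C[C@H](CO[Si](C)(C)C(C)(C)C)[C@@H](c1ccc(O[Si](C)(C)C(C)(C)C)c(O[Si](C)(C)C(C)(C)C)c1)OC(=O)c1ccc(O[Si](C)(C)C(C)(C)C)c(O[Si](C)(C)C(C)(C)C)c1
F3 | step 13 | rac-(1S*,2R*)-1-Ar-4-hydroxy-2-(TBSOCH2)butyl 3,4-bis(tert-butyldimethylsilyloxy)benzoate | OCC[C@H](CO[Si](C)(C)C(C)(C)C)[C@@H](c1ccc(O[Si](C)(C)C(C)(C)C)c(O[Si](C)(C)C(C)(C)C)c1)OC(=O)c1ccc(O[Si](C)(C)C(C)(C)C)c(O[Si](C)(C)C(C)(C)C)c1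
F4 | step 13 | rac-(3R*,4S*)-4-Ar-4-(ArCO2)-3-(TBSOCH2)butanoic acid | OC(=O)C[C@H](CO[Si](C)(C)C(C)(C)C)[C@@H](c1ccc(O[Si](C)(C)C(C)(C)C)c(O[Si](C)(C)C(C)(C)C)c1)OC(=O)c1ccc(O[Si](C)(C)C(C)(C)C)c(O[Si](C)(C)C(C)(C)C)c1
F5 | step 13 | rac-(S*)-Ar[(3R*)-5-oxotetrahydrofuran-3-yl]methyl 3,4-bis(tert-butyldimethylsilyloxy)benzoate | O=C1C[C@H](CO1)[C@@H](c1ccc(O[Si](C)(C)C(C)(C)C)c(O[Si](C)(C)C(C)(C)C)c1)OC(=O)c1ccc(O[Si](C)(C)C(C)(C)C)c(O[Si](C)(C)C(C)(C)C)c1
F6 | step 13 | rac-4,6-di-Ar-6-hydroxytetrahydro-1H,3H-furo[3,4-c]furan-1-one (cis-fused hemiketal, C6 undefined) | O=C2[C@@H]1[C@H](CO2)[C@@H](c3ccc(O[Si](C)(C)C(C)(C)C)c(O[Si](C)(C)C(C)(C)C)c3)OC1(O)c1ccc(O[Si](C)(C)C(C)(C)C)c(O[Si](C)(C)C(C)(C)C)c1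
F7 | step 16 | rac-(3aR*,4S*,6R*,6aR*)-4,6-di-Ar-tetrahydro-1H,3H-furo[3,4-c]furan-1-one (both aryls convex) | O=C2[C@@H]1[C@H](CO2)[C@@H](c3ccc(O[Si](C)(C)C(C)(C)C)c(O[Si](C)(C)C(C)(C)C)c3)O[C@H]1c1ccc(O[Si](C)(C)C(C)(C)C)c(O[Si](C)(C)C(C)(C)C)c1
F8 | step 16 | [(2R,3S,4R,5S)-2,5-di-Ar-tetrahydrofuran-3,4-diyl]dimethanol (meso) | OC[C@@H]1[C@H](CO)[C@@H](c2ccc(O[Si](C)(C)C(C)(C)C)c(O[Si](C)(C)C(C)(C)C)c2)O[C@H]1c1ccc(O[Si](C)(C)C(C)(C)C)c(O[Si](C)(C)C(C)(C)C)c1
F9 | step 8 | 3,4-bis(tert-butyldimethylsilyloxy)benzyl bromide | BrCc1ccc(O[Si](C)(C)C(C)(C)C)c(O[Si](C)(C)C(C)(C)C)c1
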